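**Retrosynthetic overview**
1. The eight-membered oxocine ring is closed last: the C2'–O–C(CH3)2 bond comes from acid-mediated Markovnikov cyclo-etherification of a 3-prenyl chain, merged with removal of the two ring B benzyl ethers.
2. The 7-OMe group comes from chemoselective methylation of the non-chelated 7-OH of a 5,7-dihydroxyflavone.
3. Key disconnection: ring C (O1–C2 and C4–C4a) is made in one thermal annulation of D3h-symmetric phloroglucinol with an α-prenyl aroylacetate. Ring closure onto one of three equivalent hydroxyls breaks the symmetry and fixes the ring A pattern.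
4. The α-prenyl β-keto ester is made in one pot from 2',4'-bis(benzyloxy)acetophenone, diethyl carbonate and prenyl bromide.
5. Ring order: rings A and B are bought as arenes, then ring C (pyranone), then the eight-membered oxocine ring.

Assumption: the target SMILES has no stereocentre and cyclointegrin is achiral (the dihydrooxocine ring is taken as conformationally mobile), so no enantiocontrol is needed; 1-[2,4-bis(benzyloxy)phenyl]ethan-1-one is taken as a catalogue compound.

**Step 1**
Reactants: 1 1-[2,4-bis(benzyloxy)phenyl]ethan-1-one; 2 diethyl carbonate; 3 prenyl bromide (1-bromo-3-methylbut-2-ene)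
Product: 5 ethyl 2-[2,4-bis(benzyloxy)benzoyl]-5-methylhex-4-enoate (racemic), via sodium enolate 4 (not isolated)
Conditions: NaH (2.2 equiv), 2 (3 equiv), THF, reflux, 3 h; then AcOH (1.2 equiv), 0 °C; then 3 (1.05 equiv), NaI (5 mol %), DMF, 0 °C → rt
Reagents that add atoms: diethyl carbonate CCOC(=O)OCC; prenyl bromide CC(C)=CCBr
Why: Claisen condensation of the ketone enolate with diethyl carbonate gives the stabilised β-keto ester enolate 4, which, once the ethoxide by-product is neutralised with AcOH, undergoes SN2 C-alkylation by the soft allylic bromide; the new α-stereocentre is formed racemic and disappears in step 2.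

**Step 2**
Reactants: 5 ethyl 2-[2,4-bis(benzyloxy)benzoyl]-5-methylhex-4-enoate; 6 phloroglucinol (benzene-1,3,5-triol)
Product: 10 2-[2,4-bis(benzyloxy)phenyl]-5,7-dihydroxy-3-(3-methylbut-2-en-1-yl)-4H-chromen-4-one, via aroylketene 7 (not isolated), via aryl ester 8 (not isolated), via diketone 9 (not isolated)
Conditions: 6 (anhydrous, 2.5 equiv), neat melt, 240 °C, Ar, 20 min (microwave or sand bath, EtOH and H2O allowed to distil off); water trituration removes excess 6
Reagents that add atoms: phloroglucinol Oc1cc(O)cc(O)c1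
Why: Mentzer pyrone synthesis, in which thermal loss of ethanol from 5 gives aroylketene 7, this O-acylates phloroglucinol to 8, a thermal Fries-type O-to-C acyl shift gives 9 and cyclodehydration onto an ortho hydroxyl closes ring C; because every carbon and oxygen of phloroglucinol is equivalent only one 5,7-dihydroxy regioisomer can form, the symmetry is broken in this single operation, and no stereocentre remains (the α-carbon of 5 becomes sp2 C3).

**Step 3**
Reactants: 10 2-[2,4-bis(benzyloxy)phenyl]-5,7-dihydroxy-3-(3-methylbut-2-en-1-yl)-4H-chromen-4-one; 11 iodomethane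
Product: 12 2-[2,4-bis(benzyloxy)phenyl]-5-hydroxy-7-methoxy-3-(3-methylbut-2-en-1-yl)-4H-chromen-4-one
Conditions: MeI (1.1 equiv), K2CO3 (1.2 equiv), acetone, rt → 40 °C, 6 h
Reagents that add atoms: iodomethane CI
Why: Williamson etherification under weak-base control, selective because the 5-OH is locked in a hydrogen bond to the C4 carbonyl while the 7-OH is an acidic vinylogous carboxylic acid, so one equivalent of MeI methylates only O7; no stereocentre is formed.

**Step 4**
Reactants: 12 2-[2,4-bis(benzyloxy)phenyl]-5-hydroxy-7-methoxy-3-(3-methylbut-2-en-1-yl)-4H-chromen-4-one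
Product: 14 cyclointegrin, via triphenol 13 (not isolated)
Conditions: CF3CO2H–CH2Cl2 (2:1), C6HMe5 (10 equiv), 0 °C → rt, 16 h; aq. NaHCO3 work-up
Reagents that add atoms: none
Why: Acidolytic debenzylation (benzyl cations removed by Friedel–Crafts capture on pentamethylbenzene) frees the 2'- and 4'-hydroxyls, and the same acid protonates the prenyl alkene to the tertiary cation, which the 2'-OH, held beside it by the rigid 2-aryl-3-alkylchromone, captures in a Markovnikov cyclo-etherification to the eight-membered ring, while attack by the C4 carbonyl oxygen is reversible and unproductive; no stereocentre is formed.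

**Compound list**
1 | 1-[2,4-bis(benzyloxy)phenyl]ethan-1-one | CC(=O)c1ccc(OCc2ccccc2)cc1OCc1ccccc1 | starting material
2 | diethyl carbonate | CCOC(=O)OCC | starting material
3 | prenyl bromide (1-bromo-3-methylbut-2-ene) | CC(C)=CCBr | starting material
4 | sodium enolate of ethyl 3-[2,4-bis(benzyloxy)phenyl]-3-oxopropanoate | CCOC(=O)[CH-]C(=O)c1ccc(OCc2ccccc2)cc1OCc1ccccc1.[Na+] | intermediate
5 | ethyl 2-[2,4-bis(benzyloxy)benzoyl]-5-methylhex-4-enoate (racemic) | CCOC(=O)C(CC=C(C)C)C(=O)c1ccc(OCc2ccccc2)cc1OCc1ccccc1 | intermediate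
6 | phloroglucinol (benzene-1,3,5-triol) | Oc1cc(O)cc(O)c1 | starting material
7 | 2-[2,4-bis(benzyloxy)benzoyl]-5-methylhexa-1,4-dien-1-one (aroylketene) | O=C=C(CC=C(C)C)C(=O)c1ccc(OCc2ccccc2)cc1OCc1ccccc1 | intermediate
8 | 3,5-dihydroxyphenyl 2-[2,4-bis(benzyloxy)benzoyl]-5-methylhex-4-enoate (aryl ester, racemic) | CC(C)=CCC(C(=O)Oc1cc(O)cc(O)c1)C(=O)c1ccc(OCc2ccccc2)cc1OCc1ccccc1 | intermediate
9 | 1-[2,4-bis(benzyloxy)phenyl]-2-(3-methylbut-2-en-1-yl)-3-(2,4,6-trihydroxyphenyl)propane-1,3-dione (racemic, enolisable) | CC(C)=CCC(C(=O)c1c(O)cc(O)cc1O)C(=O)c1ccc(OCc2ccccc2)cc1OCc1ccccc1 | intermediate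
10 | 2-[2,4-bis(benzyloxy)phenyl]-5,7-dihydroxy-3-(3-methylbut-2-en-1-yl)-4H-chromen-4-one | O=c1c(CC=C(C)C)c(-c2ccc(OCc3ccccc3)cc2OCc2ccccc2)oc2cc(O)cc(O)c12 | intermediate
11 | iodomethane | CI | starting material
12 | 2-[2,4-bis(benzyloxy)phenyl]-5-hydroxy-7-methoxy-3-(3-methylbut-2-en-1-yl)-4H-chromen-4-one | COc1cc(O)c2c(=O)c(CC=C(C)C)c(-c3ccc(OCc4ccccc4)cc3OCc3ccccc3)oc2c1 | intermediate
13 | 2-(2,4-dihydroxyphenyl)-5-hydroxy-7-methoxy-3-(3-methylbut-2-en-1-yl)-4H-chromen-4-one (triphenol) | COc1cc(O)c2c(=O)c(CC=C(C)C)c(-c3ccc(O)cc3O)oc2c1 | intermediate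
14 | cyclointegrin (5-hydroxy-7-methoxyflavone with C3 joined through CH2CH2C(CH3)2 to the 2'-oxygen, 4'-OH free; achiral) | COc1cc(O)c2c(=O)c3c(oc2c1)-c1ccc(O)cc1OC(C)(C)CC3 | target

**Step count**
Total steps: 4. Longest linear sequence: 4 steps (1 → 5 → 10 → 12 → 14).

**Steps most likely to fail, with fallbacks**

Step 2 (thermal annulation). The risks are decomposition of the α-prenyl keto ester or its ketene at 240 °C and a second annulation on the product. The fallback builds the same 1,3-dicarbonyl at low temperature with the polarity reversed, and it sets out from 5. Krapcho de-ethoxycarbonylation (LiCl, wet DMSO, 150 °C) gives 1-[2,4-bis(benzyloxy)phenyl]-5-methylhex-4-en-1-one F2. Its lithium enolate (LiN(SiMe3)2, 3 equiv, THF, −78 °C → 0 °C) is C-acylated by 5-hydroxy-7-methoxy-2,2-dimethyl-4H-1,3-benzodioxin-4-one F3, which is obtained from the catalogued 5,7-dihydroxy acetonide by MeI/K2CO3 methylation of its non-chelated 7-OH. Acetone is expelled and the product is 1-[2,4-bis(benzyloxy)phenyl]-3-(2,6-dihydroxy-4-methoxyphenyl)-2-(3-methylbut-2-en-1-yl)propane-1,3-dione F4. Warming F4 in AcOH (80 °C) cyclodehydrates it onto either of its two equivalent hydroxyls, which again breaks the symmetry of the ring A unit. The route is rejoined at 12, and step 3 is then not needed.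

Step 4 (one-pot debenzylation and eight-membered ring closure). The risks are slow or incomplete benzyl cleavage, C-benzylation of ring A, and an unfavourable equilibrium between the ether, the alkene and the tertiary trifluoroacetate. The fallback separates deprotection from ring closure and removes the alkene first; it sets out from 12. Mukaiyama hydration (Co(acac)2, PhSiH3, O2, i-PrOH/THF, rt) gives 2-[2,4-bis(benzyloxy)phenyl]-5-hydroxy-3-(3-hydroxy-3-methylbutyl)-7-methoxy-4H-chromen-4-one F5. Hydrogenolysis (H2, Pd/C, EtOAc/MeOH), now with no alkene to lose, gives 2-(2,4-dihydroxyphenyl)-5-hydroxy-3-(3-hydroxy-3-methylbutyl)-7-methoxy-4H-chromen-4-one F6. Catalytic TsOH in toluene at 60 °C with molecular sieves then ionises the tertiary alcohol and closes the ether dehydratively, arriving at 14.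

Step 1 (one-pot carbethoxylation and prenylation). The risks are dialkylation, O-alkylation and loss of prenyl bromide to residual ethoxide. The fallback sets out from 1 and stops after the carbethoxylation (NaH, 2, THF, reflux; aqueous AcOH quench) to isolate ethyl 3-[2,4-bis(benzyloxy)phenyl]-3-oxopropanoate F1. The prenyl group is then introduced by palladium π-allyl chemistry instead of SN2: methyl 3-methylbut-2-en-1-yl carbonate, Pd(PPh3)4 (2 mol %), THF, rt (Tsuji–Trost). The methoxide released on ionisation is the only base, which suppresses dialkylation, and the soft enolate attacks the unsubstituted allyl terminus. The route is rejoined at 5.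

**Further compounds**
F1 | step 1 | ethyl 3-[2,4-bis(benzyloxy)phenyl]-3-oxopropanoate | CCOC(=O)CC(=O)c1ccc(OCc2ccccc2)cc1OCc1ccccc1
F2 | step 2 | 1-[2,4-bis(benzyloxy)phenyl]-5-methylhex-4-en-1-one | CC(C)=CCCC(=O)c1ccc(OCc2ccccc2)cc1OCc1ccccc1
F3 | step 2 | 5-hydroxy-7-methoxy-2,2-dimethyl-4H-1,3-benzodioxin-4-one | COc1cc(O)c2c(c1)OC(C)(C)OC2=O
F4 | step 2 | 1-[2,4-bis(benzyloxy)phenyl]-3-(2,6-dihydroxy-4-methoxyphenyl)-2-(3-methylbut-2-en-1-yl)propane-1,3-dione (racemic, enolisable) | COc1cc(O)c(C(=O)C(CC=C(C)C)C(=O)c2ccc(OCc3ccccc3)cc2OCc2ccccc2)c(O)c1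
F5 | step 4 | 2-[2,4-bis(benzyloxy)phenyl]-5-hydroxy-3-(3-hydroxy-3-methylbutyl)-7-methoxy-4H-chromen-4-one | COc1cc(O)c2c(=O)c(CCC(C)(C)O)c(-c3ccc(OCc4ccccc4)cc3OCc3ccccc3)oc2c1
F6 | step 4 | 2-(2,4-dihydroxyphenyl)-5-hydroxy-3-(3-hydroxy-3-methylbutyl)-7-methoxy-4H-chromen-4-one | COc1cc(O)c2c(=O)c(CCC(C)(C)O)c(-c3ccc(O)cc3O)oc2c1
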